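The gibbane core is disconnected at C8–C9 and C11–C12. One intramolecular Diels–Alder reaction of an acyclic trienone, whose vinyl ketone C9=C11 is tied through C10–C5–C6 to the 2-silyloxy diene C12=C13–C14=C8, closes rings B and C together. It exploits the cis-fused hydrindane that these rings form about the C8–C9 bond: quaternary C8 arises from an sp2 carbon, the fusion is set cis, and O13 and the C10 carbonyl emerge as a regiodefined enol ether and a ketone. The C6 ester stereocentre, set by a chirality-transferring Claisen rearrangement, steers the diene face. Ring D (ketyl–alkyne closure), the lactone (Michael addition) and ring A (metathesis, then oxidation) follow.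

Key step: step 15

Remark on the chemistry (gibberellane numbering; TMSE = 2-(trimethylsilyl)ethyl, TBS = tert-butyldimethylsilyl, TES = triethylsilyl, TMS = trimethylsilyl): C6 of the cyclisation precursor is made (R), epimeric to the target, because in the endo transition state the ester should sit beside the vinylic C14 and C6–H beside the C15 arm; C6 is a relay centre only, since it becomes sp2 in step 16 and is reset under thermodynamic control in step 18, so the lactate enantiomer used in step 1 can be matched to the facial preference that is found, and the ester is carried throughout as its TMSE ester.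

Step 1
Reactants: 1 ethyl (S)-lactate
Product: 2 ethyl (S)-2-(tert-butyldimethylsilyloxy)propanoate
Conditions: TBSCl, imidazole, DMF, 0 °C to rt
Reagents that add atoms: tert-butyldimethylsilyl chloride, CC(C)(C)[Si](C)(C)Cl
Why: Imidazole-mediated silylation of a secondary alcohol, which leaves the (S) centre untouched.

Step 2
Reactants: 2 ethyl (S)-2-(tert-butyldimethylsilyloxy)propanoate
Product: 3 (S)-2-(tert-butyldimethylsilyloxy)propanoic acid
Conditions: LiOH, THF/H2O, 0 °C; then cold 1 M HCl to pH 3
Reagents that add atoms: lithium hydroxide, [Li+].[OH-]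
Why: Ester saponification at low temperature, under which the α-silyloxy centre should not epimerise.

Step 3
Reactants: 3 (S)-2-(tert-butyldimethylsilyloxy)propanoic acid
Product: 4 (S)-2-(tert-butyldimethylsilyloxy)propanoyl chloride
Conditions: (COCl)2, DMF (cat.), CH2Cl2, 0 °C to rt; used crude
Reagents that add atoms: oxalyl chloride, O=C(Cl)C(=O)Cl
Why: Acid chloride formation through the Vilsmeier-type chloroiminium species, mild enough to keep the silyl ether and the α-centre.

Step 4
Reactants: 5 propiolic acid; 6 2-(trimethylsilyl)ethanol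
Product: 7 2-(trimethylsilyl)ethyl propiolate
Conditions: DCC, DMAP (cat.), CH2Cl2, −20 to 0 °C
Reagents that add atoms: none
Why: Steglich esterification at low temperature, which suppresses addition to the propiolate triple bond and installs the ester that is removed by fluoride at the end.

Step 5
Reactants: 7 2-(trimethylsilyl)ethyl propiolate; 8 3-bromo-1-(trimethylsilyl)-1-propyne
Product: 9 2-(trimethylsilyl)ethyl 6-(trimethylsilyl)hexa-2,5-diynoate
Conditions: CuI (cat.), Cs2CO3, DMF, rt
Reagents that add atoms: none
Why: Copper-mediated coupling of a terminal alkyne with a propargylic bromide (copper acetylide substitution), the standard entry to skipped diynes, which forms the C8–C15 bond under a mild carbonate base.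

Step 6
Reactants: 9 2-(trimethylsilyl)ethyl 6-(trimethylsilyl)hexa-2,5-diynoate
Product: 10 2-(trimethylsilyl)ethyl (E)-3-(tributylstannyl)-6-(trimethylsilyl)hex-2-en-5-ynoate
Conditions: Bu3SnLi (from Bu3SnH and LDA), CuBr·SMe2, THF, −78 °C; then 9, MeOH, −78 °C
Reagents that add atoms: tributyltin hydride, CCCC[SnH](CCCC)CCCC
Why: Stannylcupration of a 2-ynoate, in which syn addition of tin and copper across the activated triple bond and kinetic protonation should give the (E)-β-stannyl enoate with tin on C8, the unactivated silyl alkyne staying untouched.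

Step 7
Reactants: 10 2-(trimethylsilyl)ethyl (E)-3-(tributylstannyl)-6-(trimethylsilyl)hex-2-en-5-ynoate; 4 (S)-2-(tert-butyldimethylsilyloxy)propanoyl chloride
Product: 11 2-(trimethylsilyl)ethyl (2E,5S)-5-(tert-butyldimethylsilyloxy)-4-oxo-3-[3-(trimethylsilyl)prop-2-yn-1-yl]hex-2-enoate
Conditions: Pd2(dba)3 (cat.), P(2-furyl)3, toluene, 60 °C
Reagents that add atoms: none
Why: Stille acylation of the vinylstannane, which forms the C8–C14 bond with retention of the C6=C8 geometry (C14 trans to the ester).

Step 8
Reactants: 11 2-(trimethylsilyl)ethyl (2E,5S)-5-(tert-butyldimethylsilyloxy)-4-oxo-3-[3-(trimethylsilyl)prop-2-yn-1-yl]hex-2-enoate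
Product: 12 2-(trimethylsilyl)ethyl (2E,4S,5S)-5-(tert-butyldimethylsilyloxy)-4-hydroxy-3-[3-(trimethylsilyl)prop-2-yn-1-yl]hex-2-enoate
Conditions: NaBH4, CeCl3·7H2O, MeOH, −78 °C
Reagents that add atoms: none
Why: Luche 1,2-reduction, in which Felkin–Anh attack anti to the C13 silyloxy group should set (14S), syn to O13.

Step 9
Reactants: 12 2-(trimethylsilyl)ethyl (2E,4S,5S)-5-(tert-butyldimethylsilyloxy)-4-hydroxy-3-[3-(trimethylsilyl)prop-2-yn-1-yl]hex-2-enoate; 13 triethyl orthoacetate
Product: 15 (6R)-succinate diester with C10 ethyl ester and C7 TMSE ester and the (E)-C8=C14 alkene carrying the TMS-propargyl arm on C8 and (13S)-CH(OTBS)CH3 on C14, via mixed ketene acetal 14 (not isolated)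
Conditions: MeC(OEt)3 (excess), EtCO2H (cat.), 140 °C, EtOH distilled off
Reagents that add atoms: none
Why: Johnson orthoester Claisen rearrangement through a chair transition state with the C14 substituent equatorial, which forms C5–C6, transfers the C14 chirality suprafacially to C6 (R) and gives the (E)-C8=C14 bond with C13 cis to the C15 arm.

Step 10
Reactants: 15 (6R)-succinate diester
Product: 16 (6R)-C10 Weinreb amide (N-methoxy-N-methylamide) with C7 TMSE ester and (13S)-OTBS
Conditions: MeNHOMe·HCl, AlMe3, CH2Cl2, 0 °C to rt; aq. potassium sodium tartrate work-up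
Reagents that add atoms: N,O-dimethylhydroxylamine hydrochloride, CNOC.Cl
Why: Weinreb aminolysis with the aluminium amide, which should select the unhindered ethyl ester over the α-branched TMSE ester and is not basic enough to touch C6–H.

Step 11
Reactants: 16 (6R)-C10 Weinreb amide
Product: 17 (6R,13S)-allylic alcohol (free C13 hydroxyl)
Conditions: HF·pyridine, pyridine, THF, 0 °C to rt
Reagents that add atoms: none
Why: Acidic fluoride cleavage of the secondary TBS ether, conditions to which the alkynyl silane and the TMSE ester are stable.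

Step 12
Reactants: 17 (6R,13S)-allylic alcohol
Product: 18 (6R)-methyl enone (C13 ketone conjugated to the (E)-C8=C14 bond)
Conditions: Dess–Martin periodinane, NaHCO3, CH2Cl2, 0 °C to rt
Reagents that add atoms: none
Why: Dess–Martin oxidation of the allylic alcohol under buffered, non-basic conditions, which should keep the now doubly activated C6–H configurationally intact.

Step 13
Reactants: 18 (6R)-methyl enone
Product: 19 (6R)-2-silyloxy diene (C12=C13(OTBS)–C14=C8) with C10 Weinreb amide
Conditions: TBSOTf, Et3N, CH2Cl2, −78 to 0 °C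
Reagents that add atoms: tert-butyldimethylsilyl triflate, CC(C)(C)[Si](C)(C)OS(=O)(=O)C(F)(F)F
Why: Soft enolisation (silyl triflate and amine) of the methyl ketone, which removes a C12 proton kinetically and gives the cross-conjugated dienol ether without ever forming an enolate at C6.

Step 14
Reactants: 19 (6R)-2-silyloxy diene Weinreb amide; 20 vinylmagnesium bromide
Product: 21 (6R)-trienone: CH2=CH–C(=O)–CH2–CH(CO2TMSE)–C(CH2C≡C–TMS)=CH–C(OTBS)=CH2 with (E)-C8=C14
Conditions: THF, −78 to −20 °C; inverse quench into cold aq. NH4Cl; used at once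
Reagents that add atoms: none
Why: Weinreb ketone synthesis, in which the chelated tetrahedral adduct releases the vinyl ketone only on quench and the hindered TMSE ester and the silyl dienol ether are not attacked at low temperature.

Step 15
Reactants: 21 (6R)-trienone
Product: 22 cis-hydrindanone silyl enol ether (rings B and C; C10 ketone; C13=C14 enol ether; H9 syn to the C15 arm on quaternary C8; C6 ester cis to C14)
Conditions: toluene (0.01 M), BHT (cat.), 80 °C
Reagents that add atoms: none
Why: A concerted but asynchronous [4+2] cycloaddition of normal electron demand unites the C9=C11 vinyl ketone with the diene C12=C13–C14=C8, the C11–C12 bond running ahead of C8–C9; the closest known reaction type is the thermal intramolecular Diels–Alder reaction of 1,6,8-nonatrien-3-ones that carry 2-silyloxy dienes, which furnishes cis-hydrindanones. Ring B (C5–C6–C8–C9–C10) closes as the five-membered ring spanned by the three-atom tether when C8–C9 forms, and ring C (C8–C9–C11–C12–C13–C14) closes as the new cyclohexene of the suprafacial diene–dienophile union. C9 (H syn to C15) is set by the endo orientation of the tether carbonyl C10 under the diene, and C8 is set by the diene face that the C6 stereocentre selects. Because C5 must rise out of the diene plane towards C10, the two remaining C6 substituents lie close to C14 and to the inside C15 methylene, and placing C6–H next to C15 and the ester next to the vinylic C14 avoids the worse eclipsing; with (6R) this exposes the face that gives the C8 and C9 configuration of the target, the ester ending cis to C14. The step needs regioselectivity (fixed by the tether and by the silyloxy group, which pairs C12 with C11), endo selectivity and facial selectivity, and the last is the uncertain one. The regiodefined C13 enol ether survives as the masked C13 ketone.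

Step 16
Reactants: 22 cis-hydrindanone silyl enol ether
Product: 24 bicyclic enone ester (C5=C6 conjugated to the C10 ketone and the C7 ester), via C5 sulfilimine 23 (not isolated)
Conditions: LDA, THF, −78 °C; then PhS(Cl)=N-t-Bu, −78 °C
Reagents that add atoms: none
Why: Mukaiyama dehydrogenation, in which the kinetic C5 lithium enolate is sulfenylated trans to the ester and syn elimination towards C6 gives the cyclopentenone, removing the C6 stereocentre, while the far less nucleophilic silyl enol ether should not react at −78 °C.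

Step 17
Reactants: 24 bicyclic enone ester; 20 vinylmagnesium bromide; 25 propionyl chloride
Product: 27 C10 propionate (10-vinyl on the face of H9 and O10 on the opposite face), via bromomagnesium C10 alkoxide 26 (not isolated)
Conditions: CeCl3, THF, −78 °C; then EtCOCl, −78 to 0 °C
Reagents that add atoms: none
Why: CeCl3-promoted 1,2-addition of the vinyl Grignard reagent to the enone from the convex face of the cis-hydrindenone (the face of H9, anti to the C9–C11 bond) sets C10, and the tertiary alkoxide is acylated in the same flask.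

Step 18
Reactants: 27 C10 propionate
Product: 29 tricyclic 19,10-lactone (cis-fused at C5–C10; C4 methyl as epimers; C6 ester trans to C4), via potassium C6 ester enolate 28 (not isolated)
Conditions: KHMDS, THF, −78 to 0 °C; then t-BuOH, rt; aq. NH4Cl
Reagents that add atoms: none
Why: Intramolecular Michael addition (5-exo-trig) of the propionate enolate to the C5=C6 enoate delivers C4 to C5 on the face of O10, and reversible protonation under tert-butoxide should place the C6 ester trans to C4 (thermodynamic control).

Step 19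
Reactants: 29 tricyclic 19,10-lactone
Product: 30 C13 ketone with terminal alkyne (C8 propargyl)
Conditions: KF, MeOH, rt to 40 °C
Reagents that add atoms: none
Why: Fluoride-assisted methanolysis cleaves the silyl enol ether to the C13 ketone and protodesilylates the alkyne, whereas the TMSE ester, which needs unsolvated fluoride, and the hindered lactone should survive.

Step 20
Reactants: 30 C13 ketone with terminal alkyne
Product: 31 ring D alcohol (13-hydroxy and 16-methylene; rings B, C, D and lactone)
Conditions: SmI2, HMPA, t-BuOH, THF, 0 °C to rt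
Reagents that add atoms: none
Why: SmI2-mediated ketyl–alkyne cyclisation (5-exo-dig) forms C13–C16; the bridge can only close on the face of C15, which fixes the C13 configuration, and the vinyl radical is reduced and protonated to the exocyclic methylene.

Step 21
Reactants: 31 ring D alcohol
Product: 32 13-O-triethylsilyl ether
Conditions: TESOTf, 2,6-lutidine, CH2Cl2, −78 to 0 °C
Reagents that add atoms: triethylsilyl triflate, CC[Si](CC)(CC)OS(=O)(=O)C(F)(F)F
Why: Silyl triflate protection of the tertiary bridgehead alcohol, so that the later vanadium epoxidation is directed by the C1 hydroxyl alone.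

Step 22
Reactants: 32 13-O-triethylsilyl ether; 33 acrolein
Product: 34 aldol adduct (C4 quaternary with methyl cis to C6 and the C3 carbinol chain cis to the C10 vinyl; C3 epimers)
Conditions: LDA, THF, −78 °C; then acrolein, −78 °C; aq. NH4Cl at −78 °C
Reagents that add atoms: none
Why: Aldol 1,2-addition of the lactone lithium enolate (the lactone α-proton is more acidic than the hindered C6–H) to acrolein from the convex face, anti to the C5–C6 bond, sets C4.

Step 23
Reactants: 34 aldol adduct
Product: 35 tetracyclic 3-hydroxy-1-ene (ring A closed; C3 epimers)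
Conditions: second-generation Grubbs catalyst (5 mol%), CH2Cl2, 40 °C
Reagents that add atoms: none
Why: Ring-closing metathesis of the two terminal vinyl groups forms C1=C2 and ring A, and only the C4 epimer with C3 cis to C1 can close.

Step 24
Reactants: 35 tetracyclic 3-hydroxy-1-ene
Product: 36 3-oxo-1-ene
Conditions: Dess–Martin periodinane, NaHCO3, CH2Cl2, 0 °C
Reagents that add atoms: none
Why: Dess–Martin oxidation of the allylic alcohol, which converges both C3 epimers to one enone.

Step 25
Reactants: 36 3-oxo-1-ene
Product: 37 1β,2β-epoxy-3-ketone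
Conditions: t-BuOOH, DBU, CH2Cl2, 0 °C
Reagents that add atoms: tert-butyl hydroperoxide, CC(C)(C)OO
Why: Weitz–Scheffer nucleophilic epoxidation, in which the peroxide anion adds to C1 on the β-face (that of H5, opposite the lactone bridge) and closes to the epoxide while isolated alkenes stay inert.

Step 26
Reactants: 37 1β,2β-epoxy-3-ketone
Product: 39 1β-hydroxy-2-ene, via epoxy hydrazone 38 (not isolated)
Conditions: N2H4·H2O, AcOH, MeOH (degassed), 0 °C to rt
Reagents that add atoms: none
Why: Wharton transposition, in which the hydrazone fragments with loss of N2 to the C2=C3 alkene and the C1 alkoxide, so the 1β-oxygen configuration set in step 25 is retained.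

Step 27
Reactants: 39 1β-hydroxy-2-ene
Product: 40 doubly protected target (13-O-TES ether; C7 TMSE ester; 1β-hydroxy-2β,3β-epoxide)
Conditions: VO(acac)2 (cat.), t-BuOOH, CH2Cl2, 0 °C to rt
Reagents that add atoms: tert-butyl hydroperoxide, CC(C)(C)OO
Why: Vanadium-catalysed hydroxyl-directed epoxidation delivers oxygen syn to the axial 1β-hydroxyl (2β,3β), also the face opposite the lactone bridge, and the silylated O13 leaves C16=C17 untouched.

Step 28
Reactants: 40 doubly protected target
Product: 41 the target gibberellin (1β,13-dihydroxy-2β,3β-epoxy-16-ene 19,10-lactone 7-oic acid)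
Conditions: TBAF, THF, 0 °C to rt; aq. NH4Cl, then extraction at pH 3
Reagents that add atoms: none
Why: Fluoride cleaves the triethylsilyl ether and triggers β-elimination of the TMSE ester, a near-neutral deprotection that should spare the epoxide, the lactone and the allylic tertiary alcohol.

Compound list
1 | ethyl (S)-lactate | C[C@H](O)C(=O)OCC | starting material
2 | ethyl (S)-2-(tert-butyldimethylsilyloxy)propanoate | C[C@H](O[Si](C)(C)C(C)(C)C)C(=O)OCC | intermediate
3 | (S)-2-(tert-butyldimethylsilyloxy)propanoic acid | C[C@H](O[Si](C)(C)C(C)(C)C)C(=O)O | intermediate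
4 | (S)-2-(tert-butyldimethylsilyloxy)propanoyl chloride | C[C@H](O[Si](C)(C)C(C)(C)C)C(=O)Cl | intermediate
5 | propiolic acid | C#CC(=O)O | starting material
6 | 2-(trimethylsilyl)ethanol | C[Si](C)(C)CCO | starting material
7 | 2-(trimethylsilyl)ethyl propiolate | C#CC(=O)OCC[Si](C)(C)C | intermediate
8 | 3-bromo-1-(trimethylsilyl)-1-propyne | C[Si](C)(C)C#CCBr | starting material
9 | 2-(trimethylsilyl)ethyl 6-(trimethylsilyl)hexa-2,5-diynoate | C[Si](C)(C)C#CCC#CC(=O)OCC[Si](C)(C)C | intermediate
10 | 2-(trimethylsilyl)ethyl (E)-3-(tributylstannyl)-6-(trimethylsilyl)hex-2-en-5-ynoate | C[Si](C)(C)CCOC(=O)/C=C(\CC#C[Si](C)(C)C)[Sn](CCCC)(CCCC)CCCC | intermediate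
11 | 2-(trimethylsilyl)ethyl (2E,5S)-5-(tert-butyldimethylsilyloxy)-4-oxo-3-[3-(trimethylsilyl)prop-2-yn-1-yl]hex-2-enoate | C[C@H](O[Si](C)(C)C(C)(C)C)C(=O)/C(CC#C[Si](C)(C)C)=C/C(=O)OCC[Si](C)(C)C | intermediate
12 | 2-(trimethylsilyl)ethyl (2E,4S,5S)-5-(tert-butyldimethylsilyloxy)-4-hydroxy-3-[3-(trimethylsilyl)prop-2-yn-1-yl]hex-2-enoate | C[C@H](O[Si](C)(C)C(C)(C)C)[C@@H](O)/C(CC#C[Si](C)(C)C)=C/C(=O)OCC[Si](C)(C)C | intermediate
13 | triethyl orthoacetate | CC(OCC)(OCC)OCC | starting material
14 | mixed ketene acetal (C14–O–C(OEt)=CH2) | C[C@H](O[Si](C)(C)C(C)(C)C)[C@@H](OC(=C)OCC)/C(CC#C[Si](C)(C)C)=C/C(=O)OCC[Si](C)(C)C | intermediate (not isolated)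
15 | (6R)-succinate diester (C10 ethyl ester, C7 TMSE ester, (E)-C8=C14, 13S) | CCOC(=O)C[C@@H](C(=O)OCC[Si](C)(C)C)/C(CC#C[Si](C)(C)C)=C/[C@H](C)O[Si](C)(C)C(C)(C)C | intermediate
16 | (6R)-C10 Weinreb amide | CON(C)C(=O)C[C@@H](C(=O)OCC[Si](C)(C)C)/C(CC#C[Si](C)(C)C)=C/[C@H](C)O[Si](C)(C)C(C)(C)C | intermediate
17 | (6R,13S)-allylic alcohol | CON(C)C(=O)C[C@@H](C(=O)OCC[Si](C)(C)C)/C(CC#C[Si](C)(C)C)=C/[C@H](C)O | intermediate
18 | (6R)-methyl enone | CON(C)C(=O)C[C@@H](C(=O)OCC[Si](C)(C)C)/C(CC#C[Si](C)(C)C)=C/C(C)=O | intermediate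
19 | (6R)-2-silyloxy diene Weinreb amide | CON(C)C(=O)C[C@@H](C(=O)OCC[Si](C)(C)C)/C(CC#C[Si](C)(C)C)=C/C(O[Si](C)(C)C(C)(C)C)=C | intermediate
20 | vinylmagnesium bromide | C=C[Mg]Br | starting material
21 | (6R)-trienone, precursor of the key step | C=CC(=O)C[C@@H](C(=O)OCC[Si](C)(C)C)/C(CC#C[Si](C)(C)C)=C/C(O[Si](C)(C)C(C)(C)C)=C | intermediate
22 | cis-hydrindanone silyl enol ether, product of the key step | C[Si](C)(C)C#CC[C@]23C=C(O[Si](C)(C)C(C)(C)C)CC[C@H]2C(=O)C[C@H]3C(=O)OCC[Si](C)(C)C | intermediate
23 | C5 sulfilimine (C5 configuration not defined) | C[Si](C)(C)C#CC[C@]23C=C(O[Si](C)(C)C(C)(C)C)CC[C@H]2C(=O)C(S(=NC(C)(C)C)c1ccccc1)[C@H]3C(=O)OCC[Si](C)(C)C | intermediate (not isolated)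
24 | bicyclic enone ester (C5=C6) | C[Si](C)(C)C#CC[C@]23C=C(O[Si](C)(C)C(C)(C)C)CC[C@H]2C(=O)C=C3C(=O)OCC[Si](C)(C)C | intermediate
25 | propionyl chloride | CCC(=O)Cl | starting material
26 | bromomagnesium C10 alkoxide | C[Si](C)(C)C#CC[C@]23C=C(O[Si](C)(C)C(C)(C)C)CC[C@H]2[C@](O[Mg]Br)(C=C)C=C3C(=O)OCC[Si](C)(C)C | intermediate (not isolated)
27 | C10 propionate | C[Si](C)(C)C#CC[C@]23C=C(O[Si](C)(C)C(C)(C)C)CC[C@H]2[C@](OC(=O)CC)(C=C)C=C3C(=O)OCC[Si](C)(C)C | intermediate
28 | potassium C6 ester enolate | C[Si](C)(C)C#CC[C@]23C=C(O[Si](C)(C)C(C)(C)C)CC[C@H]2[C@@]1(C=C)OC(=O)C(C)[C@H]1C3=C(O[K])OCC[Si](C)(C)C | intermediate (not isolated)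
29 | tricyclic 19,10-lactone (C4 epimers) | C[Si](C)(C)C#CC[C@]23C=C(O[Si](C)(C)C(C)(C)C)CC[C@H]2[C@@]1(C=C)OC(=O)C(C)[C@H]1[C@@H]3C(=O)OCC[Si](C)(C)C | intermediate
30 | C13 ketone with terminal alkyne (C4 epimers) | C#CC[C@]23CC(=O)CC[C@H]2[C@@]1(C=C)OC(=O)C(C)[C@H]1[C@@H]3C(=O)OCC[Si](C)(C)C | intermediate
31 | ring D alcohol (C4 epimers) | C=C1C[C@]23C[C@@]1(O)CC[C@H]2[C@@]4(C=C)OC(=O)C(C)[C@H]4[C@@H]3C(=O)OCC[Si](C)(C)C | intermediate
32 | 13-O-triethylsilyl ether (C4 epimers) | C=C1C[C@]23C[C@@]1(O[Si](CC)(CC)CC)CC[C@H]2[C@@]4(C=C)OC(=O)C(C)[C@H]4[C@@H]3C(=O)OCC[Si](C)(C)C | intermediate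
33 | acrolein | C=CC=O | starting material
34 | aldol adduct (C3 epimers) | C=C1C[C@]23C[C@@]1(O[Si](CC)(CC)CC)CC[C@H]2[C@@]4(C=C)OC(=O)[C@](C)(C(O)C=C)[C@H]4[C@@H]3C(=O)OCC[Si](C)(C)C | intermediate
35 | tetracyclic 3-hydroxy-1-ene (C3 epimers) | C=C1C[C@]23C[C@@]1(O[Si](CC)(CC)CC)CC[C@H]2[C@@]12OC(=O)[C@@](C)([C@H]1[C@@H]3C(=O)OCC[Si](C)(C)C)C(O)C=C2 | intermediate
36 | 3-oxo-1-ene | C=C1C[C@]23C[C@@]1(O[Si](CC)(CC)CC)CC[C@H]2[C@@]12OC(=O)[C@@](C)([C@H]1[C@@H]3C(=O)OCC[Si](C)(C)C)C(=O)C=C2 | intermediate
37 | 1β,2β-epoxy-3-ketone | C=C1C[C@]23C[C@@]1(O[Si](CC)(CC)CC)CC[C@H]2[C@@]12OC(=O)[C@@](C)([C@H]1[C@@H]3C(=O)OCC[Si](C)(C)C)C(=O)[C@H]4O[C@H]42 | intermediate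
38 | epoxy hydrazone | C=C1C[C@]23C[C@@]1(O[Si](CC)(CC)CC)CC[C@H]2[C@@]12OC(=O)[C@@](C)([C@H]1[C@@H]3C(=O)OCC[Si](C)(C)C)C(=NN)[C@H]4O[C@H]42 | intermediate (not isolated)
39 | 1β-hydroxy-2-ene | C=C1C[C@]23C[C@@]1(O[Si](CC)(CC)CC)CC[C@H]2[C@@]12OC(=O)[C@@](C)([C@H]1[C@@H]3C(=O)OCC[Si](C)(C)C)C=C[C@H]2O | intermediate
40 | doubly protected target (13-O-TES ether, C7 TMSE ester, 1β-hydroxy-2β,3β-epoxide) | C=C1C[C@]23C[C@@]1(O[Si](CC)(CC)CC)CC[C@H]2[C@@]12OC(=O)[C@@](C)([C@H]1[C@@H]3C(=O)OCC[Si](C)(C)C)[C@H]1O[C@H]1[C@H]2O | intermediate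
41 | the target gibberellin (1β,13-dihydroxy-2β,3β-epoxy-16-ene 19,10-lactone 7-oic acid) | C=C1C[C@]23C[C@@]1(O)CC[C@H]2[C@@]12OC(=O)[C@@](C)([C@H]1[C@@H]3C(=O)O)[C@H]1O[C@H]1[C@H]2O | target

Total step count: 28. Longest linear sequence: 25 steps (steps 4 to 28, from propiolic acid 5 to 41); steps 1 to 3 make the acid chloride 4 that enters at step 7.

Steps most likely to fail

Step 15. The dienophile may approach the other diene face relative to C6 (the facial sense rests on a conformational prediction), or closure may be slow because the inside C15 arm strains the s-cis diene, so that the vinyl ketone polymerises. Fallback, an anionic route from 18 back to 22: vinylmagnesium bromide 20 would convert the Weinreb amide enone 18 into the vinyl ketone enone F1; LiHMDS at −78 °C would remove a proton from the C12 methyl group, the kinetic site, and the cross-conjugated lithium dienolate, a far more electron-rich diene than the silyl ether, should cyclise at low temperature as an anion-accelerated process, formally an intramolecular double Michael addition that joins C12 to C11 and C9 to C8 within a lithium chelate; TBSCl would then trap the resulting C13 enolate regiospecifically as 22.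

Step 17. The vinyl nucleophile may add in conjugate fashion to the doubly activated C5=C6 bond or to the wrong face of C10, and acylation of the hindered, doubly allylic alkoxide may fail or the ester may ionise. Fallback, an alkynyl surrogate with separate acylation from 24 back to 29: ethynylmagnesium bromide with CeCl3 would give the propargylic alcohol F2 (a slim nucleophile that adds 1,2 and gives a carbinol that acylates more readily and resists ionisation); propionic anhydride with DMAP would give the propionate F3; KHMDS-mediated Michael lactonisation as in step 18 would give the ethynyl lactone F4; semihydrogenation of the terminal alkyne (H2, Pd/CaCO3 poisoned with Pb(OAc)2, quinoline), which the silylated alkyne should resist, would return to 29.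

Step 26. Hydrazine may attack the lactone, or the β-keto lactone may undergo retro-Claisen cleavage, faster than the hydrazone fragments. Fallback, a radical fragmentation from 37 back to 39: NaBH4 with CeCl3 would reduce the ketone to the epoxy alcohol F5 (either C3 epimer serves); 1,1'-thiocarbonyldiimidazole would give the imidazolyl thiocarbonate F6; Bu3SnH with AIBN would generate the C3 radical, which opens the adjacent epoxide to the C2=C3 alkene and a C1 alkoxy radical that the stannane reduces, giving 39 with the 1β-oxygen unchanged.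

Further compounds
F1 | step 15 | (6R)-vinyl ketone methyl enone | C=CC(=O)C[C@@H](C(=O)OCC[Si](C)(C)C)/C(CC#C[Si](C)(C)C)=C/C(C)=O
F2 | step 17 | C10 ethynyl carbinol | C[Si](C)(C)C#CC[C@]23C=C(O[Si](C)(C)C(C)(C)C)CC[C@H]2[C@](O)(C#C)C=C3C(=O)OCC[Si](C)(C)C
F3 | step 17 | C10 ethynyl propionate | C[Si](C)(C)C#CC[C@]23C=C(O[Si](C)(C)C(C)(C)C)CC[C@H]2[C@](OC(=O)CC)(C#C)C=C3C(=O)OCC[Si](C)(C)C
F4 | step 17 | 10-ethynyl 19,10-lactone (C4 epimers) | C[Si](C)(C)C#CC[C@]23C=C(O[Si](C)(C)C(C)(C)C)CC[C@H]2[C@@]1(C#C)OC(=O)C(C)[C@H]1[C@@H]3C(=O)OCC[Si](C)(C)C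
F5 | step 26 | 1β,2β-epoxy-3-ol (C3 epimers) | C=C1C[C@]23C[C@@]1(O[Si](CC)(CC)CC)CC[C@H]2[C@@]12OC(=O)[C@@](C)([C@H]1[C@@H]3C(=O)OCC[Si](C)(C)C)C(O)[C@H]4O[C@H]42
F6 | step 26 | 3-O-(imidazol-1-ylthiocarbonyl) epoxy alcohol | C=C1C[C@]23C[C@@]1(O[Si](CC)(CC)CC)CC[C@H]2[C@@]12OC(=O)[C@@](C)([C@H]1[C@@H]3C(=O)OCC[Si](C)(C)C)C(OC(=S)n5ccnc5)[C@H]4O[C@H]42
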